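## Retrosynthetic overview

1. The C2–C3 oxirane is cis to the C5 side chain, which nucleophilic epoxidation of the C1 enone cannot give; it is therefore installed by hydroxyl-directed epoxidation of a 1β-allylic alcohol, followed by oxidation to the ketone and desilylation.
2. The 1β-alcohol comes from a C1 dimethyl ketal (hydrolysis, Luche reduction); the 4α-OH comes from Luche reduction of a C4 ketone; the angelate is put on the side-chain carbinol by esterification.
3. Key disconnection: the C5–side-chain bond, made by a semipinacol 1,2-alkenyl shift from C4 to C5 in a cis-epoxy p-quinol ketal. This sets C5, unveils the 6α-OH and returns the C4 ketone.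
4. The epoxy quinol comes from an alkenyllithium (2-bromoacrolein, allylboration, cross-metathesis) and an epoxy quinone monoketal (m-cresol, oxidative dearomatisation, asymmetric nucleophilic epoxidation).
5. Ring order: the carbocycle comes intact from m-cresol; the C5–C6 oxirane is made first and consumed in the shift; the C2–C3 oxirane is made third from last.

Assumption: 2-bromoacrolein and (−)-B-allyldiisopinocampheylborane are bought; the facial senses in steps 1 and 5 are taken from the usual models, and the antipodal borane or L-DIPT is used if they prove opposite.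

Conventions: ring locants follow the target (C1 ketone, C2 methyl, C3, C4 carbinol, C5 side chain, C6 acetoxy); β is the ring face carrying the C5 side chain in the target, α the other face; SC(OX) = (3S)-7-methyl-3-(OX)-octa-1,6-dien-2-yl.

## Route

Step 1
Reactants: 1 2-bromoprop-2-enal
Product: 2 (S)-2-bromohexa-1,5-dien-3-ol
Conditions: (−)-Ipc2B(allyl), Et2O, −78 °C; then NaOH, H2O2, 0 °C
Reagents that add atoms: (−)-B-allyldiisopinocampheylborane, C[C@H]1[C@@H](C[C@@H]2C[C@H]1C2(C)C)B(CC=C)[C@@H]1C[C@@H]2C[C@H]([C@H]1C)C2(C)C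
Why: Brown allylboration through a closed chair transition state in which the pinanyl groups select one aldehyde face, setting the (S) carbinol centre that later carries the angelate.

Step 2
Reactants: 2 (S)-2-bromohexa-1,5-dien-3-ol
Product: 3 (S)-2-bromo-3-(triethylsilyloxy)hexa-1,5-diene
Conditions: TESCl, imidazole, CH2Cl2, 0 °C
Reagents that add atoms: chlorotriethylsilane, CC[Si](Cl)(CC)CC
Why: Routine silylation that makes the carbinol compatible with the later organolithium; the stereocentre is untouched.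

Step 3
Reactants: 3 (S)-2-bromo-3-(triethylsilyloxy)hexa-1,5-diene
Product: 4 (S)-2-bromo-7-methyl-3-(triethylsilyloxy)octa-1,6-diene
Conditions: 2-methyl-2-butene (solvent), second-generation Grubbs catalyst RuCl2(=CHPh)(PCy3)(H2IMes) (3 mol %), 40 °C
Reagents that add atoms: 2-methyl-2-butene, CC=C(C)C
Why: Cross-metathesis turns the terminal allyl group into the prenyl group; the 1,1-disubstituted bromoalkene does not take part.

Step 4
Reactants: 5 3-methylphenol
Product: 7 4,4-dimethoxy-3-methylcyclohexa-2,5-dien-1-one, via 4-methoxy-3-methylphenol 6 (not isolated)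
Conditions: PhI(OAc)2 (2.2 equiv), MeOH, 0 °C to rt
Reagents that add atoms: methanol, CO
Why: Oxidative dearomatisation with the trivalent iodine reagent: para-methoxylation gives 6, which is oxidised again in methanol to the p-quinone monoketal (no stereocentre).

Step 5
Reactants: 7 4,4-dimethoxy-3-methylcyclohexa-2,5-dien-1-one
Product: 8 (1S,6R)-5,5-dimethoxy-4-methyl-7-oxabicyclo[4.1.0]hept-3-en-2-one
Conditions: Ph3COOH, NaN(SiMe3)2, D-(−)-DIPT, 4 Å MS, toluene, −50 °C
Reagents that add atoms: trityl hydroperoxide, OOC(c1ccccc1)(c1ccccc1)c1ccccc1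
Why: Tartrate-mediated nucleophilic (Weitz–Scheffer) epoxidation, a known reaction of quinone monoketals: the peroxide anion attacks the unsubstituted enone arm (the other β-carbon carries the methyl group) and the sodium tartrate aggregate selects the α-face, setting C5 and C6.

Step 6
Reactants: 4 (S)-2-bromo-7-methyl-3-(triethylsilyloxy)octa-1,6-diene; 8 (1S,6R)-5,5-dimethoxy-4-methyl-7-oxabicyclo[4.1.0]hept-3-en-2-one
Product: 10 4β-SC(OTES)-4α-hydroxy-5α,6α-epoxy-1,1-dimethoxy-2-methylcyclohex-2-ene, via alkenyllithium 9 (not isolated)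
Conditions: t-BuLi (2.05 equiv), Et2O, −78 °C; then 8, THF, −78 °C; H2O
Reagents that add atoms: tert-butyllithium, [Li]C(C)(C)C (lithium stays in 9 only)
Why: Br/Li exchange, then 1,2-addition of the alkenyllithium to the ketone anti to the adjacent oxirane oxygen, which puts the alkenyl group β and the tertiary hydroxyl α at C4, cis to the epoxide.

Step 7
Reactants: 10 4β-SC(OTES)-4α-hydroxy-5α,6α-epoxy-1,1-dimethoxy-2-methylcyclohex-2-ene
Product: 12 5β-SC(OTES)-6α-acetoxy-1,1-dimethoxy-2-methylcyclohex-2-en-4-one, via hydroxy ketone 11 (not isolated)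
Conditions: ZnBr2 (1.2 equiv), CH2Cl2, −20 to 0 °C; then pyridine, Ac2O, DMAP (cat.), 0 °C
Reagents that add atoms: acetic anhydride, CC(=O)OC(C)=O
Why: Proposed new method: semipinacol 1,2-alkenyl shift in a cis-epoxy p-quinol monoketal with a 1,1-disubstituted alkenyl migrating group; ZnBr2 bridges the carbinol oxygen and the syn oxirane oxygen, the C5–O bond breaks only as the β-alkenyl group (antiperiplanar to it) moves from C4 to C5 with inversion, so C5 becomes β-alkenyl, C6 keeps its α-oxygen and C4 becomes a conjugated enone carbonyl (the driving force), while the ring vinyl carbon is gauche to the breaking bond and does not migrate and the ketal tolerates ZnBr2 at low temperature; the closest known reaction is the Lewis-acid semipinacol rearrangement of tertiary 2,3-epoxy alcohols to β-hydroxy ketones (Tsuchihashi–Suzuki type), not yet shown on quinol ketal epoxides or with this migrating group; acetylation in the same flask caps the only free hydroxyl.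

Step 8
Reactants: 12 5β-SC(OTES)-6α-acetoxy-1,1-dimethoxy-2-methylcyclohex-2-en-4-one
Product: 13 5β-SC(OTES)-6α-acetoxy-4α-hydroxy-1,1-dimethoxy-2-methylcyclohex-2-ene
Conditions: NaBH4, CeCl3·7H2O, MeOH, −78 °C
Reagents that add atoms: none
Why: Luche 1,2-reduction; hydride adds axially to the half-chair with the C5 and C6 substituents equatorial, giving the equatorial 4α-alcohol trans to the side chain, and it removes the elimination-prone β-acetoxy ketone.

Step 9
Reactants: 13 5β-SC(OTES)-6α-acetoxy-4α-hydroxy-1,1-dimethoxy-2-methylcyclohex-2-ene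
Product: 14 5β-SC(OTES)-6α-acetoxy-4α-(tert-butyldimethylsilyloxy)-1,1-dimethoxy-2-methylcyclohex-2-ene
Conditions: TBSCl, imidazole, DMF, rt
Reagents that add atoms: tert-butylchlorodimethylsilane, CC(C)(C)[Si](C)(C)Cl
Why: Silylation masks the C4 hydroxyl so that it cannot steer the later vanadium epoxidation to the α-face; no stereocentre changes.

Step 10
Reactants: 14 5β-SC(OTES)-6α-acetoxy-4α-(tert-butyldimethylsilyloxy)-1,1-dimethoxy-2-methylcyclohex-2-ene
Product: 15 5β-SC(OH)-6α-acetoxy-4α-(tert-butyldimethylsilyloxy)-1,1-dimethoxy-2-methylcyclohex-2-ene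
Conditions: PPTS, MeOH, 0 °C to rt
Reagents that add atoms: none
Why: Acid methanolysis removes the more labile triethylsilyl ether selectively, while methanol as solvent keeps the dimethyl ketal and the TBS ether stays.

Step 11
Reactants: 15 5β-SC(OH)-6α-acetoxy-4α-(tert-butyldimethylsilyloxy)-1,1-dimethoxy-2-methylcyclohex-2-ene; 16 angelic acid
Product: 18 5β-SC(OAng)-6α-acetoxy-4α-(tert-butyldimethylsilyloxy)-1,1-dimethoxy-2-methylcyclohex-2-ene, via mixed anhydride 17 (not isolated)
Conditions: 16, 2,4,6-trichlorobenzoyl chloride, Et3N, toluene, rt; then 15, 80 °C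
Reagents that add atoms: 2,4,6-trichlorobenzoyl chloride, O=C(Cl)c1c(Cl)cc(Cl)cc1Cl (its atoms stay in 17 only)
Why: Yamaguchi-type esterification through the mixed anhydride without DMAP, conditions known to give angelates without Z-to-E isomerisation; the carbinol configuration is untouched and no β-acyloxy ketone is present at this stage.

Step 12
Reactants: 18 5β-SC(OAng)-6α-acetoxy-4α-(tert-butyldimethylsilyloxy)-1,1-dimethoxy-2-methylcyclohex-2-ene
Product: 19 5β-SC(OAng)-6α-acetoxy-4α-(tert-butyldimethylsilyloxy)-2-methylcyclohex-2-en-1-one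
Conditions: oxalic acid, wet SiO2, CH2Cl2, rt
Reagents that add atoms: water, O
Why: Mild acid hydrolysis of the allylic dimethyl ketal to the conjugated enone, done while C2–C3 is still an alkene so that the oxocarbenium ion is allyl-stabilised; TBS ether, acetate and angelate survive.

Step 13
Reactants: 19 5β-SC(OAng)-6α-acetoxy-4α-(tert-butyldimethylsilyloxy)-2-methylcyclohex-2-en-1-one
Product: 20 5β-SC(OAng)-6α-acetoxy-4α-(tert-butyldimethylsilyloxy)-2-methylcyclohex-2-en-1β-ol
Conditions: NaBH4, CeCl3·7H2O, MeOH, −78 to −40 °C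
Reagents that add atoms: none
Why: Luche reduction; axial hydride delivery in the all-equatorial half-chair gives the equatorial 1β-alcohol, trans to the 6α-acetate (as carvone gives cis-carveol), which places a directing hydroxyl on the β-face.

Step 14
Reactants: 20 5β-SC(OAng)-6α-acetoxy-4α-(tert-butyldimethylsilyloxy)-2-methylcyclohex-2-en-1β-ol
Product: 21 5β-SC(OAng)-6α-acetoxy-4α-(tert-butyldimethylsilyloxy)-2β,3β-epoxy-2-methylcyclohexan-1β-ol
Conditions: VO(acac)2 (5 mol %), t-BuOOH, CH2Cl2, 0 °C to rt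
Reagents that add atoms: tert-butyl hydroperoxide, CC(C)(C)OO
Why: Hydroxyl-directed vanadium-catalysed epoxidation: the vanadate ester of the 1β-alcohol delivers oxygen to the β-face of the adjacent alkene only, leaving the prenyl, methylene and angelate alkenes alone, and sets C2 and C3 cis to the side chain and anti to the 4α-silyloxy group.

Step 15
Reactants: 21 5β-SC(OAng)-6α-acetoxy-4α-(tert-butyldimethylsilyloxy)-2β,3β-epoxy-2-methylcyclohexan-1β-ol
Product: 22 5β-SC(OAng)-6α-acetoxy-4α-(tert-butyldimethylsilyloxy)-2β,3β-epoxy-2-methylcyclohexan-1-one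
Conditions: Dess–Martin periodinane, NaHCO3, CH2Cl2, 0 °C to rt
Reagents that add atoms: none
Why: Dess–Martin oxidation of the secondary epoxy alcohol to the α,β-epoxy ketone under buffered conditions; C6 keeps the more stable equatorial acetate.

Step 16
Reactants: 22 5β-SC(OAng)-6α-acetoxy-4α-(tert-butyldimethylsilyloxy)-2β,3β-epoxy-2-methylcyclohexan-1-one
Product: 23 CNP0272666.1
Conditions: HF·pyridine, pyridine, THF, 0 °C to rt
Reagents that add atoms: none
Why: Buffered fluoride cleavage of the secondary TBS ether, which spares the epoxy ketone, the α-acetoxy ketone and the angelate and frees the 4α-hydroxyl of the target.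

## Compound list

1 | 2-bromoprop-2-enal (2-bromoacrolein) | C=C(Br)C=O | starting material
2 | (S)-2-bromohexa-1,5-dien-3-ol | C=C(Br)[C@H](CC=C)O | intermediate
3 | (S)-2-bromo-3-(triethylsilyloxy)hexa-1,5-diene | C=C(Br)[C@H](CC=C)O[Si](CC)(CC)CC | intermediate
4 | (S)-2-bromo-7-methyl-3-(triethylsilyloxy)octa-1,6-diene | C=C(Br)[C@H](CC=C(C)C)O[Si](CC)(CC)CC | intermediate
5 | 3-methylphenol (m-cresol) | Cc1cccc(O)c1 | starting material
6 | 4-methoxy-3-methylphenol | COc1ccc(O)cc1C | intermediate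
7 | 4,4-dimethoxy-3-methylcyclohexa-2,5-dien-1-one | COC1(OC)C=CC(=O)C=C1C | intermediate
8 | (1S,6R)-5,5-dimethoxy-4-methyl-7-oxabicyclo[4.1.0]hept-3-en-2-one (5α,6α-epoxide, C4 ketone, C1 dimethyl ketal) | O=C1C=C(C)C(OC)(OC)[C@@H]2O[C@H]12 | intermediate
9 | [(3S)-7-methyl-3-(triethylsilyloxy)octa-1,6-dien-2-yl]lithium | C=C([Li])[C@H](CC=C(C)C)O[Si](CC)(CC)CC | intermediate
10 | (1S,2S,6R)-5,5-dimethoxy-4-methyl-2-[(3S)-7-methyl-3-(triethylsilyloxy)octa-1,6-dien-2-yl]-7-oxabicyclo[4.1.0]hept-3-en-2-ol (4β-SC(OTES), 4α-OH, 5α,6α-epoxide) | C=C([C@@]1(O)C=C(C)C(OC)(OC)[C@@H]2O[C@H]12)[C@H](CC=C(C)C)O[Si](CC)(CC)CC | intermediate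
11 | 5β-SC(OTES)-6α-hydroxy-1,1-dimethoxy-2-methylcyclohex-2-en-4-one | C=C([C@H]1C(=O)C=C(C)C(OC)(OC)[C@@H]1O)[C@H](CC=C(C)C)O[Si](CC)(CC)CC | intermediate
12 | 5β-SC(OTES)-6α-acetoxy-1,1-dimethoxy-2-methylcyclohex-2-en-4-one | C=C([C@H]1C(=O)C=C(C)C(OC)(OC)[C@@H]1OC(C)=O)[C@H](CC=C(C)C)O[Si](CC)(CC)CC | intermediate
13 | 5β-SC(OTES)-6α-acetoxy-4α-hydroxy-1,1-dimethoxy-2-methylcyclohex-2-ene | C=C([C@H]1[C@H](O)C=C(C)C(OC)(OC)[C@@H]1OC(C)=O)[C@H](CC=C(C)C)O[Si](CC)(CC)CC | intermediate
14 | 5β-SC(OTES)-6α-acetoxy-4α-(tert-butyldimethylsilyloxy)-1,1-dimethoxy-2-methylcyclohex-2-ene | C=C([C@H]1[C@H](O[Si](C)(C)C(C)(C)C)C=C(C)C(OC)(OC)[C@@H]1OC(C)=O)[C@H](CC=C(C)C)O[Si](CC)(CC)CC | intermediate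
15 | 5β-SC(OH)-6α-acetoxy-4α-(tert-butyldimethylsilyloxy)-1,1-dimethoxy-2-methylcyclohex-2-ene | C=C([C@H]1[C@H](O[Si](C)(C)C(C)(C)C)C=C(C)C(OC)(OC)[C@@H]1OC(C)=O)[C@H](CC=C(C)C)O | intermediate
16 | angelic acid, (Z)-2-methylbut-2-enoic acid | C/C=C(/C)C(=O)O | starting material
17 | (Z)-2-methylbut-2-enoic 2,4,6-trichlorobenzoic anhydride | C/C=C(/C)C(=O)OC(=O)c1c(Cl)cc(Cl)cc1Cl | intermediate
18 | 5β-SC(OAng)-6α-acetoxy-4α-(tert-butyldimethylsilyloxy)-1,1-dimethoxy-2-methylcyclohex-2-ene (Ang = angeloyl) | C=C([C@H]1[C@H](O[Si](C)(C)C(C)(C)C)C=C(C)C(OC)(OC)[C@@H]1OC(C)=O)[C@H](CC=C(C)C)OC(=O)/C(C)=C\C | intermediate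
19 | 5β-SC(OAng)-6α-acetoxy-4α-(tert-butyldimethylsilyloxy)-2-methylcyclohex-2-en-1-one | C=C([C@H]1[C@H](O[Si](C)(C)C(C)(C)C)C=C(C)C(=O)[C@@H]1OC(C)=O)[C@H](CC=C(C)C)OC(=O)/C(C)=C\C | intermediate
20 | 5β-SC(OAng)-6α-acetoxy-4α-(tert-butyldimethylsilyloxy)-2-methylcyclohex-2-en-1β-ol | C=C([C@H]1[C@H](O[Si](C)(C)C(C)(C)C)C=C(C)[C@@H](O)[C@@H]1OC(C)=O)[C@H](CC=C(C)C)OC(=O)/C(C)=C\C | intermediate
21 | 5β-SC(OAng)-6α-acetoxy-4α-(tert-butyldimethylsilyloxy)-2β,3β-epoxy-2-methylcyclohexan-1β-ol | C=C([C@H]1[C@H](O[Si](C)(C)C(C)(C)C)[C@H]2O[C@@]2(C)[C@@H](O)[C@@H]1OC(C)=O)[C@H](CC=C(C)C)OC(=O)/C(C)=C\C | intermediate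
22 | 5β-SC(OAng)-6α-acetoxy-4α-(tert-butyldimethylsilyloxy)-2β,3β-epoxy-2-methylcyclohexan-1-one (4-O-TBS ether of the target) | C=C([C@H]1[C@H](O[Si](C)(C)C(C)(C)C)[C@H]2O[C@@]2(C)C(=O)[C@@H]1OC(C)=O)[C@H](CC=C(C)C)OC(=O)/C(C)=C\C | intermediate
23 | CNP0272666.1: 5β-SC(OAng)-6α-acetoxy-4α-hydroxy-2β,3β-epoxy-2-methylcyclohexan-1-one | C=C([C@H]1[C@H](O)[C@H]2O[C@@]2(C)C(=O)[C@@H]1OC(C)=O)[C@H](CC=C(C)C)OC(=O)/C(C)=C\C | target

## Step count and risks

Total step count: 16. Longest linear sequence: 14 steps (steps 1–3, then 6–16, from 1 to 23); the m-cresol branch (steps 4–5) joins at step 6.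

The three steps most likely to fail:

Step 7 (the proposed new semipinacol shift). The risks are ionisation of the ketal or of the doubly allylic carbinol, or bromohydrin formation, instead of the shift. The fallback uses known reactions, sets out from 7 and 9 and comes back at 11. Johnson iodination of 7 (I2, pyridine, CH2Cl2) gives 2-iodo-4,4-dimethoxy-5-methylcyclohexa-2,5-dien-1-one F3, iodinated on the unsubstituted enone arm. Transmetalation of 9 with ZnCl2 gives [(3S)-7-methyl-3-(triethylsilyloxy)octa-1,6-dien-2-yl]zinc chloride F4. Negishi coupling of F3 and F4 with Pd(PPh3)4 (zerovalent palladium) gives 4,4-dimethoxy-5-methyl-2-SC(OTES)-cyclohexa-2,5-dien-1-one F5. Enantioselective conjugate borylation of the substituted enone arm (B2pin2, CuCl, NaOt-Bu, a chiral bisphosphine, MeOH) gives 5β-SC(OTES)-6α-(pinacolboryl)-1,1-dimethoxy-2-methylcyclohex-2-en-4-one F6, with C5 settling trans by protonation. Oxidation with NaBO3·4H2O, with retention at carbon, gives 11, which is acetylated as in step 7.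

Step 5 (asymmetric epoxidation). The enantioselectivity on a β-methyl-substituted monoketal is not assured. The fallback replaces catalyst control by separation of diastereomers; it sets out from 7 and comes back at 10. Epoxidation of 7 with t-BuOOH and DBU (CH2Cl2, 0 °C) gives racemic epoxide, that is 8 together with (1R,6S)-5,5-dimethoxy-4-methyl-7-oxabicyclo[4.1.0]hept-3-en-2-one F1. Addition of enantiopure 9 as in step 6 gives 10 and the diastereomeric adduct (1R,2R,6S)-5,5-dimethoxy-4-methyl-2-SC(OTES)-7-oxabicyclo[4.1.0]hept-3-en-2-ol F2. The two are separated on silica and 10 goes on.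

Step 11 (angeloylation). The risks are isomerisation to the tiglate or a sluggish reaction at the hindered allylic carbinol. The fallback builds the Z-alkene on the ester instead; it sets out from 15 and comes back at 18. Esterification of 15 with 2-[bis(2,2,2-trifluoroethoxy)phosphoryl]propanoic acid (DCC, DMAP cat., CH2Cl2) gives 5β-SC(O-phosphonopropanoyl)-6α-acetoxy-4α-(tert-butyldimethylsilyloxy)-1,1-dimethoxy-2-methylcyclohex-2-ene F7. Still–Gennari olefination with acetaldehyde (KN(SiMe3)2, 18-crown-6, THF, −78 °C) gives the Z-configured 2-methylbut-2-enoate 18.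

Further compounds

F1 | step 5 | (1R,6S)-5,5-dimethoxy-4-methyl-7-oxabicyclo[4.1.0]hept-3-en-2-one | O=C1C=C(C)C(OC)(OC)[C@H]2O[C@@H]12
F2 | step 5 | (1R,2R,6S)-5,5-dimethoxy-4-methyl-2-[(3S)-7-methyl-3-(triethylsilyloxy)octa-1,6-dien-2-yl]-7-oxabicyclo[4.1.0]hept-3-en-2-ol | C=C([C@]1(O)C=C(C)C(OC)(OC)[C@H]2O[C@@H]12)[C@H](CC=C(C)C)O[Si](CC)(CC)CC
F3 | step 7 | 2-iodo-4,4-dimethoxy-5-methylcyclohexa-2,5-dien-1-one | O=C1C=C(C)C(OC)(OC)C=C1I
F4 | step 7 | [(3S)-7-methyl-3-(triethylsilyloxy)octa-1,6-dien-2-yl]zinc chloride | C=C([Zn]Cl)[C@H](CC=C(C)C)O[Si](CC)(CC)CC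
F5 | step 7 | 4,4-dimethoxy-5-methyl-2-[(3S)-7-methyl-3-(triethylsilyloxy)octa-1,6-dien-2-yl]cyclohexa-2,5-dien-1-one | C=C(C1=CC(OC)(OC)C(C)=CC1=O)[C@H](CC=C(C)C)O[Si](CC)(CC)CC
F6 | step 7 | 5β-SC(OTES)-6α-(4,4,5,5-tetramethyl-1,3,2-dioxaborolan-2-yl)-1,1-dimethoxy-2-methylcyclohex-2-en-4-one | C=C([C@H]1C(=O)C=C(C)C(OC)(OC)[C@@H]1B1OC(C)(C)C(C)(C)O1)[C@H](CC=C(C)C)O[Si](CC)(CC)CC
F7 | step 11 | 5β-SC(O-2-[bis(2,2,2-trifluoroethoxy)phosphoryl]propanoyl)-6α-acetoxy-4α-(tert-butyldimethylsilyloxy)-1,1-dimethoxy-2-methylcyclohex-2-ene | C=C([C@H]1[C@H](O[Si](C)(C)C(C)(C)C)C=C(C)C(OC)(OC)[C@@H]1OC(C)=O)[C@H](CC=C(C)C)OC(=O)C(C)P(=O)(OCC(F)(F)F)OCC(F)(F)F
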